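Catalyst at 8.00 × 10⁻⁴ M gives the first step a pseudo-first-order constant of 0.00992 s⁻¹, against a dissolution coefficient of 0.00526 s⁻¹.

    starting material + catalyst ⇌ target + catalyst, rate k1*[starting material]*[catalyst] forward; the back reaction follows from the equilibrium constant (K1 = 1.7, k1 = 12.4 M⁻¹ s⁻¹)
    target + catalyst ⇌ isomer of the product + catalyst, rate k2*[catalyst]*[target] forward; the back reaction follows from the equilibrium constant (K2 = 2.7, k2 = 10.6 M⁻¹ s⁻¹)
    solid substrate ⇌ starting material, rate k3*(cs3 - [starting material]) while solid is left; crystals form when [starting material] > cs3 (cs3 = 0.34 M, k3 = 0.00526 s⁻¹)

solid substrate 0.80 M; catalyst 0.1 mol%; time 10 min

1. how much target there is at 10 min, in percent of the solid substrate charged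
2. concentration of starting material in solution at 10 min, in percent of saturation

- given per volume of solution although it is solid: solid substrate
- at the start none of the solid substrate is in solution
- starting material means what is dissolved; the solid is not counted in it
- run time (flask): 10 min

The solid feeds starting material and the first step drains it. Between the two, its life is 65.9 s, short against 10 min, so I treat feed and drain as balanced while solid is left. Without target this gives 0.118 M. I call this the holding level: the concentration at which dissolution just matches the forward first step. It is 34.7% of saturation, before any correction. The correction is the way back from target, which adds 0.384 times the target concentration to starting material.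

For a high estimate, which is no strict ceiling, I give target its equilibrium share, 23.3%, of the whole charge. Starting material then stands at 0.190 M. For a low estimate, I hold starting material at that level, and dissolution then delivers 0.475 M by 10 min. I assume target holds its equilibrium share of this, 0.111 M. So I commit to a yield between 13.8% and 23.3%, and saturation between 47.2% and 55.7%.

The forecast, 21.8% and 52.9%, lies inside this bracket, and says “solid remains and the linear treatment holds throughout”. The simulation gives 21.8% and 52.9%.

In this flask, holding level plus correction, with the simulated target, gives 54.4% of saturation, against 52.9% simulated, and solid substrate still stands at 19.8%. The holding level is 14.7% of this flask's charge. The neighbour flask with 0.20 M of solid substrate has a quarter of the catalyst, and its holding level is 0.231 M, more than its whole charge. At 10.0 min its solid substrate stands at 0%, and starting material holds the most, 39.8%, with target at 34.4%.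

(All constants are made up; no experiment stands behind them.)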